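## Retrosynthetic overview

- **Feature.** In the pyrone ring, O1–C6(Et)–C5(Me) is an intact 3-pentanone unit, and C2–C3–C4 plus the bridge CH2 is a benzylmalonyl unit. The arene 2'-OH is ortho to the bridge carbon C1', so C2 can be held beforehand as the carbonyl of a six-membered aryl lactone (a 2-oxochroman ring).
- **Key disconnections.** C4–C5 is made by C-acylation of the 3-pentanone enol silane with a 2-oxochroman-3-carbonyl chloride. O1–C2 is made when the enol oxygen on C6 displaces the 2'-aryloxide from the lactone carbonyl. The bridge carbon is never a free electrophile, so CH2-linked homodimers are excluded.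
- **Chromanone acid.** It comes from conjugate reduction of a coumarin-3-carboxylic acid, which is made from the C1' salicylaldehyde and Meldrum's acid.
- **Arene.** It comes from 5-methoxyresorcinol. Two directed lithiations of the bis-MOM ether place prenyl at C3' and the (R)-2-methylbutanoyl group at C5' (Weinreb amide). Vilsmeier formylation then fills C1', the last free position.
- **Ring order.** The arene is bought, the lactone ring of the coumarin/chromanone is closed in step 7, and the pyrone ring is closed last in step 12 as the chromanone ring opens.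

Key step: step 12

Assumption: (R)-2-methylbutanoic acid is bought as the single enantiomer, and the malonate-type carbon of the chromanone intermediates is configurationally labile, so it is drawn without configuration.

## Route

Step 1
Reactants: 1 5-methoxyresorcinol
Product: 2 1-methoxy-3,5-bis(methoxymethoxy)benzene
Conditions: MOMCl (2.6 equiv), EtN(iPr)2 (3 equiv), CH2Cl2, 0 °C → rt
Reagents that add atoms: chloromethyl methyl ether, COCCl
Why: Base-mediated O-alkylation of both phenols (Williamson-type acetal ether formation) installs two MOM ethers, which protect the phenols and serve as the strongest directing groups for the lithiations that follow.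

Step 2
Reactants: 2 1-methoxy-3,5-bis(methoxymethoxy)benzene; 3 prenyl bromide
Product: 5 5-methoxy-1,3-bis(methoxymethoxy)-2-(3-methylbut-2-en-1-yl)benzene, via aryllithium 4 (not isolated)
Conditions: n-BuLi (1.1 equiv), THF, 0 °C, 1 h; then 3 (1.3 equiv), −78 °C → rt
Reagents that add atoms: none
Why: Directed ortho-metalation removes the proton between the two chelating OMOM groups, the most acidic ring position, and SN2 alkylation of 4 by the primary allylic bromide puts the prenyl group on the future C3' and leaves a symmetric arene.

Step 3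
Reactants: 6 (R)-2-methylbutanoic acid
Product: 8 (R)-N-methoxy-N,2-dimethylbutanamide, via acyl imidazole 7 (not isolated)
Conditions: CDI (1.1 equiv), CH2Cl2, 0 °C → rt; then MeNHOMe·HCl (1.3 equiv), rt
Reagents that add atoms: N,O-dimethylhydroxylamine hydrochloride, CNOC.Cl
Why: Weinreb amide formation through the acyl imidazole needs neither an acid chloride nor a tertiary amine, so no ketene or enolate can form and the (R) centre of 6 is carried over unchanged.

Step 4
Reactants: 5 5-methoxy-1,3-bis(methoxymethoxy)-2-(3-methylbut-2-en-1-yl)benzene; 8 (R)-N-methoxy-N,2-dimethylbutanamide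
Product: 11 (R)-1-[6-methoxy-2,4-bis(methoxymethoxy)-3-(3-methylbut-2-en-1-yl)phenyl]-2-methylbutan-1-one, via aryllithium 9 (not isolated), via lithium hemiaminal 10 (not isolated)
Conditions: n-BuLi (1.1 equiv), THF, 0 °C, 1.5 h; then 8 (1.2 equiv), −78 → 0 °C; then AcOH (1.5 equiv), −20 °C
Reagents that add atoms: none
Why: A second directed ortho-metalation takes one of the two equivalent protons between OMe and OMOM, and the Weinreb ketone synthesis stops at chelate 10 until the acidic quench, so the acyl group enters at the future C5' with no regioisomer, no Lewis acid that could cleave the neighbouring OMe and no enolisable ketone in basic medium; the (R) centre comes from 8.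

Step 5
Reactants: 11 (R)-1-[6-methoxy-2,4-bis(methoxymethoxy)-3-(3-methylbut-2-en-1-yl)phenyl]-2-methylbutan-1-one
Product: 12 (R)-1-[2,4-dihydroxy-6-methoxy-3-(3-methylbut-2-en-1-yl)phenyl]-2-methylbutan-1-one
Conditions: HCl (0.5 M in MeOH, catalytic), 40 °C, short reaction time
Reagents that add atoms: none
Why: Acid-catalysed acetal exchange with methanol frees both phenols under the mild conditions commonly used for MOM ethers of ortho-prenylated phenols, and short contact with dilute acid should prevent both chroman formation from the prenyl group and enolisation of the now hydrogen-bonded ketone.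

Step 6
Reactants: 12 (R)-1-[2,4-dihydroxy-6-methoxy-3-(3-methylbut-2-en-1-yl)phenyl]-2-methylbutan-1-one
Product: 14 2,4-dihydroxy-6-methoxy-5-[(R)-2-methylbutanoyl]-3-(3-methylbut-2-en-1-yl)benzaldehyde, via aryl iminium chloride 13 (not isolated)
Conditions: (chloromethylene)dimethyliminium chloride (1.3 equiv), MeCN, 0 °C → rt; then H2O, rt
Reagents that add atoms: (chloromethylene)dimethyliminium chloride, C[N+](C)=CCl.[Cl-]; water, O
Why: In this Vilsmeier–Haack formylation the one free ring carbon (future C1') is activated by all three oxygen substituents and should react at 0 °C far faster than the hindered branched ketone or the isolated trisubstituted alkene, while amine/magnesium-salt or strong Lewis acid formylations, which threaten the stereocentre or the prenyl group, are avoided.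

Step 7
Reactants: 14 2,4-dihydroxy-6-methoxy-5-[(R)-2-methylbutanoyl]-3-(3-methylbut-2-en-1-yl)benzaldehyde; 15 Meldrum's acid
Product: 17 7-hydroxy-5-methoxy-6-[(R)-2-methylbutanoyl]-8-(3-methylbut-2-en-1-yl)-2-oxo-2H-chromene-3-carboxylic acid, via arylidene Meldrum's acid 16 (not isolated)
Conditions: 15 (1.2 equiv), piperidinium acetate (10 mol %), EtOH, rt → 60 °C
Reagents that add atoms: none
Why: Knoevenagel condensation, followed by attack of 2'-OH (the only phenol ortho to the new alkene) on a Meldrum's acid carbonyl with loss of acetone, is the standard synthesis of coumarin-3-carboxylic acids from salicylaldehydes and assembles the bridge carbon with the three malonyl carbons that become pyrone C2, C3 and C4.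

Step 8
Reactants: 17 7-hydroxy-5-methoxy-6-[(R)-2-methylbutanoyl]-8-(3-methylbut-2-en-1-yl)-2-oxo-2H-chromene-3-carboxylic acid
Product: 18 7-hydroxy-5-methoxy-6-[(R)-2-methylbutanoyl]-8-(3-methylbut-2-en-1-yl)-2-oxochromane-3-carboxylic acid (C3 epimers)
Conditions: Hantzsch ester (diethyl 2,6-dimethyl-1,4-dihydropyridine-3,5-dicarboxylate, 1.4 equiv), SiO2, toluene, 60 °C, dark
Reagents that add atoms: none
Why: Hantzsch ester transfer hydrogenation delivers hydride to the β-carbon of the alkene that carries two geminal acceptors (the lactone carbonyl and the hydrogen-bonded CO2H, further activated on silica gel) and leaves the isolated prenyl alkene and the aryl ketone alone; the new C3 centre is a labile malonate-type centre, formed as both epimers and erased in step 12.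

Step 9
Reactants: 18 7-hydroxy-5-methoxy-6-[(R)-2-methylbutanoyl]-8-(3-methylbut-2-en-1-yl)-2-oxochromane-3-carboxylic acid
Product: 19 tert-butyldimethylsilyl 7-(tert-butyldimethylsilyloxy)-5-methoxy-6-[(R)-2-methylbutanoyl]-8-(3-methylbut-2-en-1-yl)-2-oxochromane-3-carboxylate
Conditions: TBSOTf (2.2 equiv), 2,6-lutidine (3 equiv), CH2Cl2, −40 → 0 °C; rapid cold work-up, used crude
Reagents that add atoms: tert-butyldimethylsilyl triflate, CC(C)(C)[Si](C)(C)OS(=O)(=O)C(F)(F)F
Why: Silylation with the silyl triflate and a hindered non-nucleophilic pyridine base converts the chelated 7-OH (the later 4'-OH) into the silyl ether and the acid into the silyl ester in one operation, with no nucleophile that could open the aryl lactone and no base strong enough to enolise the ketone.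

Step 10
Reactants: 19 tert-butyldimethylsilyl 7-(tert-butyldimethylsilyloxy)-5-methoxy-6-[(R)-2-methylbutanoyl]-8-(3-methylbut-2-en-1-yl)-2-oxochromane-3-carboxylate
Product: 20 7-(tert-butyldimethylsilyloxy)-5-methoxy-6-[(R)-2-methylbutanoyl]-8-(3-methylbut-2-en-1-yl)-2-oxochromane-3-carbonyl chloride
Conditions: (COCl)2 (1.2 equiv), DMF (5 mol %), CH2Cl2, 0 °C → rt; evaporated and used at once
Reagents that add atoms: oxalyl chloride, O=C(Cl)C(=O)Cl
Why: Silyl esters are known to give acid chlorides with oxalyl chloride and catalytic DMF (chloroiminium catalysis) under neutral conditions, the silyl group leaving as the silyl chloride, so no HCl arises that could add to the prenyl alkene or cleave the aryl silyl ether.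

Step 11
Reactants: 21 3-pentanone
Product: 22 (Z)-trimethyl(pent-2-en-3-yloxy)silane
Conditions: TMSOTf (1.1 equiv), Et3N (1.3 equiv), Et2O, 0 °C → rt; distillation
Reagents that add atoms: trimethylsilyl triflate, C[Si](C)(C)OS(=O)(=O)C(F)(F)F
Why: Soft enolisation with a silyl triflate and triethylamine gives the enol silane of a symmetric ketone, so there is no regiochemical issue, and the alkene geometry (mainly Z) disappears in the pyrone.

Step 12
Reactants: 20 7-(tert-butyldimethylsilyloxy)-5-methoxy-6-[(R)-2-methylbutanoyl]-8-(3-methylbut-2-en-1-yl)-2-oxochromane-3-carbonyl chloride; 22 (Z)-trimethyl(pent-2-en-3-yloxy)silane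
Product: 24 4'-O-TBS ether of the target, via tricarbonyl compound 23 (not isolated)
Conditions: 20 added to 22 (2 equiv), ZnCl2 (20 mol %), CH2Cl2, −20 °C → rt; then DBU (4 equiv), 0 °C → rt; cold aq. citric acid work-up
Reagents that add atoms: none
Why: Proposed new method: ZnCl2 activates the COCl group of 20, the nucleophilic carbon of 22 attacks it and Me3SiCl leaves, which forms C4–C5 and gives 23 with no strong base present; the closest known reactions are the Lewis-acid C-acylation of ketone enol silanes by acid chlorides and the pyrone synthesis from malonyl chlorides and enol silanes. DBU then enolises the 1,3-diketone part of 23, and the oxygen on C6 adds to the aryl lactone carbonyl C2 and drives out the 2'-aryloxide, a 6-exo-trig addition–elimination that forms O1–C2, closes the pyrone ring and opens the chromanone ring; this matches the known DBU lactonisation of 3,5-dioxo esters, the new element being a cyclic aryl ester as the acyl donor. An aryloxide departs far more easily than the alkoxide of the usual esters, and the isomerisation is pulled forward by the aromatic pyrone, which rests in the flask as its stabilised anion. No stereocentre is formed, since C3 and C5 of 23 become sp2 and all its diastereomers converge. The step needs C- rather than O-acylation, which the soft enol silane under ZnCl2 should secure, and O- rather than C-cyclisation, which the weak amidine base should secure because it cannot form the terminal carbanion that a Claisen closure to a carbocycle would need. The (R) centre should hold because its ketone, twisted between OMe and OTBS, is far less acidic than the tricarbonyl protons that take up the DBU, and attack of 22 at the lactone carbonyl instead of COCl would end in the same pyrone.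

Step 13
Reactants: 24 4'-O-TBS ether of the target
Product: 25 target CNP0233274.1
Conditions: TBAF (1.2 equiv), AcOH (1.5 equiv), THF, 0 °C
Reagents that add atoms: none
Why: Fluoride-induced cleavage of the aryl silyl ether, buffered with acetic acid so that neither phenoxide nor pyronate builds up, should free 4'-OH without touching the (R) centre, the prenyl group or the pyrone.

## Compound list

1 | 5-methoxyresorcinol | COc1cc(O)cc(O)c1 | starting material
2 | 1-methoxy-3,5-bis(methoxymethoxy)benzene | COCOc1cc(OC)cc(OCOC)c1 | intermediate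
3 | prenyl bromide (1-bromo-3-methylbut-2-ene) | CC(C)=CCBr | starting material
4 | [4-methoxy-2,6-bis(methoxymethoxy)phenyl]lithium | [Li]c1c(OCOC)cc(OC)cc1OCOC | intermediate
5 | 5-methoxy-1,3-bis(methoxymethoxy)-2-(3-methylbut-2-en-1-yl)benzene | COCOc1cc(OC)cc(OCOC)c1CC=C(C)C | intermediate
6 | (R)-2-methylbutanoic acid | OC(=O)[C@H](C)CC | starting material
7 | (R)-1-(imidazol-1-yl)-2-methylbutan-1-one | O=C([C@H](C)CC)n1ccnc1 | intermediate
8 | (R)-N-methoxy-N,2-dimethylbutanamide | CON(C)C(=O)[C@H](C)CC | intermediate
9 | [6-methoxy-2,4-bis(methoxymethoxy)-3-(3-methylbut-2-en-1-yl)phenyl]lithium | [Li]c1c(OC)cc(OCOC)c(CC=C(C)C)c1OCOC | intermediate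
10 | lithium alkoxide of the aryl/Weinreb amide adduct (hemiaminal carbon undefined, side chain R) | [Li]OC(N(C)OC)([C@H](C)CC)c1c(OC)cc(OCOC)c(CC=C(C)C)c1OCOC | intermediate
11 | (R)-1-[6-methoxy-2,4-bis(methoxymethoxy)-3-(3-methylbut-2-en-1-yl)phenyl]-2-methylbutan-1-one | O=C([C@H](C)CC)c1c(OC)cc(OCOC)c(CC=C(C)C)c1OCOC | intermediate
12 | (R)-1-[2,4-dihydroxy-6-methoxy-3-(3-methylbut-2-en-1-yl)phenyl]-2-methylbutan-1-one | O=C([C@H](C)CC)c1c(OC)cc(O)c(CC=C(C)C)c1O | intermediate
13 | aryl(dimethyl)iminium chloride at C1' | C[N+](C)=Cc1c(O)c(CC=C(C)C)c(O)c(C(=O)[C@H](C)CC)c1OC.[Cl-] | intermediate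
14 | 2,4-dihydroxy-6-methoxy-5-[(R)-2-methylbutanoyl]-3-(3-methylbut-2-en-1-yl)benzaldehyde | O=Cc1c(O)c(CC=C(C)C)c(O)c(C(=O)[C@H](C)CC)c1OC | intermediate
15 | Meldrum's acid | CC1(C)OC(=O)CC(=O)O1 | starting material
16 | 5-arylidene Meldrum's acid from 14 | CC1(C)OC(=O)C(=Cc2c(O)c(CC=C(C)C)c(O)c(C(=O)[C@H](C)CC)c2OC)C(=O)O1 | intermediate
17 | 7-hydroxy-5-methoxy-6-[(R)-2-methylbutanoyl]-8-(3-methylbut-2-en-1-yl)-2-oxo-2H-chromene-3-carboxylic acid | OC(=O)c1cc2c(OC)c(C(=O)[C@H](C)CC)c(O)c(CC=C(C)C)c2oc1=O | intermediate
18 | 7-hydroxy-5-methoxy-6-[(R)-2-methylbutanoyl]-8-(3-methylbut-2-en-1-yl)-2-oxochromane-3-carboxylic acid (C3 epimers) | OC(=O)C1Cc2c(OC)c(C(=O)[C@H](C)CC)c(O)c(CC=C(C)C)c2OC1=O | intermediate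
19 | TBS ester, 7-O-TBS ether of 18 (C3 epimers) | CC(C)(C)[Si](C)(C)OC(=O)C1Cc2c(OC)c(C(=O)[C@H](C)CC)c(O[Si](C)(C)C(C)(C)C)c(CC=C(C)C)c2OC1=O | intermediate
20 | 7-(tert-butyldimethylsilyloxy)-5-methoxy-6-[(R)-2-methylbutanoyl]-8-(3-methylbut-2-en-1-yl)-2-oxochromane-3-carbonyl chloride (C3 epimers) | O=C(Cl)C1Cc2c(OC)c(C(=O)[C@H](C)CC)c(O[Si](C)(C)C(C)(C)C)c(CC=C(C)C)c2OC1=O | intermediate
21 | 3-pentanone | CCC(=O)CC | starting material
22 | (Z)-trimethyl(pent-2-en-3-yloxy)silane | C/C=C(/CC)O[Si](C)(C)C | intermediate
23 | 3-(2-methyl-3-oxopentanoyl)chroman-2-one carrying the substituents of 20 (diastereomers) | CCC(=O)C(C)C(=O)C1Cc2c(OC)c(C(=O)[C@H](C)CC)c(O[Si](C)(C)C(C)(C)C)c(CC=C(C)C)c2OC1=O | intermediate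
24 | 3-{[4-(tert-butyldimethylsilyloxy)-2-hydroxy-6-methoxy-5-[(R)-2-methylbutanoyl]-3-(3-methylbut-2-en-1-yl)phenyl]methyl}-6-ethyl-4-hydroxy-5-methyl-2H-pyran-2-one | CCc1oc(=O)c(Cc2c(O)c(CC=C(C)C)c(O[Si](C)(C)C(C)(C)C)c(C(=O)[C@H](C)CC)c2OC)c(O)c1C | intermediate
25 | 3-{[2,4-dihydroxy-6-methoxy-5-[(R)-2-methylbutanoyl]-3-(3-methylbut-2-en-1-yl)phenyl]methyl}-6-ethyl-4-hydroxy-5-methyl-2H-pyran-2-one (CNP0233274.1) | CCc1oc(=O)c(Cc2c(O)c(CC=C(C)C)c(O)c(C(=O)[C@H](C)CC)c2OC)c(O)c1C | target

## Step count and risks

Total step count: 13.
Longest linear sequence: 11 steps (1, 2, 4, 5, 6, 7, 8, 9, 10, 12, 13).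

The single stereocentre comes from 6 and by design never sits next to an enolate. Its integrity should be checked by chiral HPLC at 12 and at 25.

Steps most likely to fail:

1. **Step 12 (bears the label "Proposed new method:").**
   - The enol silane may be acylated on oxygen.
   - Compound 20 may lose HCl and condense with itself before 22 attacks.
   - The sequence may stall at a chelated enolate of 23 that does not cyclise.
   - The fallback uses known chemistry, sets out from 22 and 12, and comes back at 25. Compound 22 is condensed with malonyl dichloride (Et2O, −20 °C → rt) to give 6-ethyl-4-hydroxy-5-methyl-2H-pyran-2-one F1. Aminomethylation of its C3 with Eschenmoser's salt (CH2Cl2, rt) gives 3-[(dimethylamino)methyl]-6-ethyl-4-hydroxy-5-methyl-2H-pyran-2-one F2. Warming F2 with 12 in MeCN should release 6-ethyl-5-methyl-3-methylidenepyran-2,4-dione F3. The one free ring carbon of 12 adds to F3, and this gives 25 directly by the established methylene bridging of acylphloroglucinols and hydroxypyrones.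

2. **Step 8.**
   - Hydride transfer may be slow, because the oxygen donors on the coumarin lower its acceptor strength.
   - Prolonged heating may then cause decarboxylation of the product acid.
   - The fallback sets out from 12 and 15, comes back at 18, and also removes steps 6 and 7. Compound 12 is aminomethylated with Eschenmoser's salt (CH2Cl2, rt) to give (R)-1-{3-[(dimethylamino)methyl]-4,6-dihydroxy-2-methoxy-5-(3-methylbut-2-en-1-yl)phenyl}-2-methylbutan-1-one F4. Warmed with excess 15 in MeCN at 50 °C, F4 should lose dimethylamine to give the ortho-quinone methide F5. The Meldrum's acid enolate traps F5 to give the 5-(2-hydroxybenzyl) Meldrum's acid F6. F6 lactonises through 2'-OH with loss of acetone to 18, so the bridge carbon enters at the correct oxidation level and no reduction is needed.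

3. **Step 4.**
   - The benzylic–allylic CH2 of the prenyl group may be deprotonated in competition with the ring proton.
   - Proton transfer may occur instead of addition when the hindered aryllithium meets the branched amide.
   - The fallback sets out from 6, 1 and 3 and comes back at 12. Compound 6 is converted with (COCl)2 and catalytic DMF into (R)-2-methylbutanoyl chloride F7. Friedel–Crafts acylation of 1 with F7 (AlCl3, CH2Cl2–MeNO2, 0 °C) gives, after separation from the regioisomeric ketone, (R)-1-(2,4-dihydroxy-6-methoxyphenyl)-2-methylbutan-1-one F8. C-alkylation of the phenoxide of F8 with 3 (KOH, H2O–MeOH, 0 °C) at the carbon between the two oxygens gives 12. This detour is shorter but less selective, and the optical purity must be checked after the Lewis acid step.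

## Further compounds

F1 | step 12 | 6-ethyl-4-hydroxy-5-methyl-2H-pyran-2-one | CCc1oc(=O)cc(O)c1C
F2 | step 12 | 3-[(dimethylamino)methyl]-6-ethyl-4-hydroxy-5-methyl-2H-pyran-2-one | CCc1oc(=O)c(CN(C)C)c(O)c1C
F3 | step 12 | 6-ethyl-5-methyl-3-methylidenepyran-2,4-dione | CCC1=C(C)C(=O)C(=C)C(=O)O1
F4 | step 8 | (R)-1-{3-[(dimethylamino)methyl]-4,6-dihydroxy-2-methoxy-5-(3-methylbut-2-en-1-yl)phenyl}-2-methylbutan-1-one | CN(C)Cc1c(O)c(CC=C(C)C)c(O)c(C(=O)[C@H](C)CC)c1OC
F5 | step 8 | ortho-quinone methide from F4 | C=C1C(=O)C(CC=C(C)C)=C(O)C(C(=O)[C@H](C)CC)=C1OC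
F6 | step 8 | 5-(2-hydroxybenzyl) Meldrum's acid from F5 and 15 | CC1(C)OC(=O)C(Cc2c(O)c(CC=C(C)C)c(O)c(C(=O)[C@H](C)CC)c2OC)C(=O)O1
F7 | step 4 | (R)-2-methylbutanoyl chloride | ClC(=O)[C@H](C)CC
F8 | step 4 | (R)-1-(2,4-dihydroxy-6-methoxyphenyl)-2-methylbutan-1-one | O=C([C@H](C)CC)c1c(OC)cc(O)cc1O
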